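## Retrosynthetic overview

1. The target comes from global MOM removal of a tris-MOM macrocycle. The only ring-forming bond is the diaryl ether C–O (ring-B C4–O–ring-A), closed by a photoinduced Cu-catalysed intramolecular O-arylation of a seco phenol/aryl iodide (22-membered ring, formed last but one).
2. The seco compound comes from cross-metathesis of a ring-B non-8-en-1-ol with a ring-A hept-6-enyl arene (E-alkene).
3. The ring-B phenol oxygen comes from directed ortho-lithiation/borylation/oxidation between two OMOM groups; the C4–C9 chain comes from a Cu-catalysed sp3–sp3 coupling at a C3 chloride.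
4. The ring-B resorcinol and the stereocentre come from purchased (R)-3-chloro-1-phenylpropan-1-ol by Ir-catalysed meta,meta′ C–H diborylation/oxidation; the stereocentre is never a reacting centre.
5. Ring A comes from 3,5-diiodophenol (MOM ether, mono-Negishi alkylation).

Assumption: the SMILES is read as (R) at the benzylic carbinol and E at the alkene; common reagents (MOMCl, oxidants, catalysts) are named with SMILES where they add atoms but are not numbered.

## Route

Step 1
Reactants: 1, (R)-3-chloro-1-phenylpropan-1-ol
Product: 2, (R)-5-(3-chloro-1-hydroxypropyl)benzene-1,3-diol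
Conditions: HBpin (1.1 equiv), then [Ir(cod)OMe]2 (2 mol%), dtbpy (4 mol%), B2pin2 (2.5 equiv), THF, 80 °C; evaporate; aq. Oxone, acetone, rt, 10 min (one pot)
Reagents that add atoms: Oxone (potassium peroxymonosulfate), [K+].[O-]S(=O)(=O)OO, supplies the two phenolic oxygens (the Bpin groups from B2pin2 are replaced)
Why: Sterically governed Ir-catalysed arene C–H borylation of a monosubstituted benzene goes meta then meta′ (the para-monoborylated arene is a dead end, removed as the mono-phenol; expected about 2:1 in favour of the 3,5-product), the alcohol is masked in situ as O–Bpin, and one-pot boronate oxidation gives the resorcinol without touching the purchased stereocentre.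

Step 2
Reactants: 2, (R)-5-(3-chloro-1-hydroxypropyl)benzene-1,3-diol
Product: 3, (R)-1-[3,5-bis(methoxymethoxy)phenyl]-3-chloropropan-1-ol
Conditions: MOMCl (2.3 equiv), K2CO3, acetone, 0 °C → rt
Reagents that add atoms: chloromethyl methyl ether (MOMCl), COCCl
Why: Williamson O-alkylation of the two phenoxides (carbonate does not deprotonate the secondary alcohol) installs OMOM groups that serve as protecting groups and as ortho-directing groups for step 4.

Step 3
Reactants: 3, (R)-1-[3,5-bis(methoxymethoxy)phenyl]-3-chloropropan-1-ol; 4, 6-bromohex-1-ene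
Product: 5, (R)-1-[3,5-bis(methoxymethoxy)phenyl]non-8-en-1-ol
Conditions: 4, Mg, THF, 20 °C → hex-5-enylMgBr (3.2 equiv); CuCl2 (3 mol%), 1-phenylpropyne (15 mol%), THF, reflux
Reagents that add atoms: hex-5-enylmagnesium bromide (from 4), C=CCCCC[Mg]Br
Why: Copper-catalysed Kumada-type C(sp3)–C(sp3) coupling of a primary alkyl chloride (alkyne-ligated cuprate, SN2 at C3), with the first equivalent of Grignard protecting the hydroxyl as its magnesium alkoxide; C1 is not involved.

Step 4
Reactants: 5, (R)-1-[3,5-bis(methoxymethoxy)phenyl]non-8-en-1-ol
Product: 6, (R)-4-(1-hydroxynon-8-en-1-yl)-2,6-bis(methoxymethoxy)phenol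
Conditions: n-BuLi (2.3 equiv), THF, 0 °C; B(OMe)3, −78 °C → rt; then 30% H2O2, aq. NaOH, 0 °C
Reagents that add atoms: hydrogen peroxide, OO (phenolic oxygen; B(OMe)3 is transient)
Why: Directed ortho-metalation: after alkoxide formation, n-BuLi lithiates the ring carbon flanked by the two cooperating OMOM groups (the alkoxide also prevents benzylic deprotonation), and borylation/oxidation converts C–Li into the phenol.

Step 5
Reactants: 7, 3,5-diiodophenol
Product: 8, 1,3-diiodo-5-(methoxymethoxy)benzene
Conditions: MOMCl, i-Pr2NEt, CH2Cl2, 0 °C → rt
Reagents that add atoms: chloromethyl methyl ether (MOMCl), COCCl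
Why: Standard phenol O-alkylation; masking this unhindered phenol prevents it from competing as a nucleophile in step 8.

Step 6
Reactants: 8, 1,3-diiodo-5-(methoxymethoxy)benzene (2.5 equiv); 9, 7-bromohept-1-ene
Product: 10, 1-(hept-6-en-1-yl)-3-iodo-5-(methoxymethoxy)benzene
Conditions: 9, Zn, LiCl, THF, 40 °C → hept-6-enylZnBr; 8, Pd(dppf)Cl2 (3 mol%), THF, 50 °C
Reagents that add atoms: hept-6-enylzinc bromide (from 9), C=CCCCCC[Zn]Br
Why: Negishi C(sp2)–C(sp3) coupling; the excess of the symmetrical diiodide makes mono-alkylation dominant (unreacted 8 is recovered) and leaves one iodide for step 8.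

Step 7
Reactants: 6, (R)-4-(1-hydroxynon-8-en-1-yl)-2,6-bis(methoxymethoxy)phenol; 10, 1-(hept-6-en-1-yl)-3-iodo-5-(methoxymethoxy)benzene (3 equiv)
Product: 11, 4-[(1R,8E)-1-hydroxy-14-[3-iodo-5-(methoxymethoxy)phenyl]tetradec-8-en-1-yl]-2,6-bis(methoxymethoxy)phenol
Conditions: Grubbs II (5 mol%), CH2Cl2, 40 °C; E isomer isolated on AgNO3–SiO2
Reagents that add atoms: none
Why: Olefin cross-metathesis of two unhindered terminal alkenes under thermodynamic control gives the 1,2-disubstituted alkene E-major (expected about 5:1); excess 10 suppresses homodimer of 6, and the Z isomer is removed by argentation chromatography.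

Step 8
Reactants: 11, 4-[(1R,8E)-1-hydroxy-14-[3-iodo-5-(methoxymethoxy)phenyl]tetradec-8-en-1-yl]-2,6-bis(methoxymethoxy)phenol
Product: 12, tris-MOM ether of the target: the 22-membered macrocyclic diaryl ether with OMOM on ring A, two OMOM on ring B ortho to the ether oxygen, free (R)-benzylic OH and E-alkene
Conditions: CuI (30 mol%), DBU (2 equiv), MeCN (1 mM), hν 300–350 nm (Pyrex), rt, Ar
Reagents that add atoms: none
Why: Proposed new method: a photoinduced Cu-catalysed macrocyclising O-arylation in which the Cu(I) aryloxide of the 2,6-dialkoxyphenol is the chromophore, its excited state transfers an electron to the tethered C–I bond, and the aryl radical recombines in-cage with Cu(II)–OAr (Cu(III), C–O reductive elimination); the phenoxide is blocked at both ortho positions and para so only O-arylation is possible, DBU does not deprotonate the aliphatic OH, and 1 mM dilution favours the 22-membered ring; the closest known reaction is the intermolecular photoinduced Cu-catalysed Ullmann-type O-arylation of phenols with aryl iodides at room temperature.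

Step 9
Reactants: 12, tris-MOM ether of the target
Product: 13, target
Conditions: 3 M HCl, MeOH–THF, 40 °C
Reagents that add atoms: none
Why: Acid-catalysed acetal hydrolysis removes the three aryl MOM ethers; the benzylic alcohol should survive because the hindered para-aryloxy group is a weak donor and the two meta oxygens are inductively withdrawing, so the stereocentre is retained.

## Compound list

1 | (R)-3-chloro-1-phenylpropan-1-ol | O[C@H](CCCl)c1ccccc1 | starting material
2 | (R)-5-(3-chloro-1-hydroxypropyl)benzene-1,3-diol | O[C@H](CCCl)c1cc(O)cc(O)c1 | intermediate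
3 | (R)-1-[3,5-bis(methoxymethoxy)phenyl]-3-chloropropan-1-ol | O[C@H](CCCl)c1cc(OCOC)cc(OCOC)c1 | intermediate
4 | 6-bromohex-1-ene | C=CCCCCBr | starting material
5 | (R)-1-[3,5-bis(methoxymethoxy)phenyl]non-8-en-1-ol | O[C@H](CCCCCCC=C)c1cc(OCOC)cc(OCOC)c1 | intermediate
6 | (R)-4-(1-hydroxynon-8-en-1-yl)-2,6-bis(methoxymethoxy)phenol | O[C@H](CCCCCCC=C)c1cc(OCOC)c(O)c(OCOC)c1 | intermediate
7 | 3,5-diiodophenol | Oc1cc(I)cc(I)c1 | starting material
8 | 1,3-diiodo-5-(methoxymethoxy)benzene | COCOc1cc(I)cc(I)c1 | intermediate
9 | 7-bromohept-1-ene | C=CCCCCCBr | starting material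
10 | 1-(hept-6-en-1-yl)-3-iodo-5-(methoxymethoxy)benzene | COCOc1cc(I)cc(CCCCCC=C)c1 | intermediate
11 | 4-[(1R,8E)-1-hydroxy-14-[3-iodo-5-(methoxymethoxy)phenyl]tetradec-8-en-1-yl]-2,6-bis(methoxymethoxy)phenol | O[C@H](CCCCCC/C=C/CCCCCc1cc(I)cc(OCOC)c1)c1cc(OCOC)c(O)c(OCOC)c1 | intermediate
12 | tris-O-MOM derivative of the target (macrocyclic diaryl ether, (R), E) | COCOc1cc2cc(c1)Oc1c(OCOC)cc(cc1OCOC)[C@H](O)CCCCCC/C=C/CCCCC2 | intermediate
13 | target | Oc1cc2cc(c1)Oc1c(O)cc(cc1O)[C@H](O)CCCCCC/C=C/CCCCC2 | target

## Summary

Total steps: 9. Longest linear sequence: 7 (steps 1, 2, 3, 4, 7, 8, 9).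

Steps most likely to fail:

1. **Step 8 (proposed photoinduced Cu macro-etherification).** Risks are hydrodeiodination, oligomers and light-induced E/Z erosion. Fallback (known chemistry, ring closed at a different bond): join 6 and 10 intermolecularly by thermal Ullmann etherification (CuI, picolinic acid, K3PO4, DMSO, 90 °C), then close the 22-membered ring at the alkene by ring-closing metathesis under high dilution.
2. **Step 1 (meta,meta′ diborylation/oxidation).** Risks are the statistical meta/para split capping the yield near 50–55%, chloride tolerance, and any Ir-mediated erosion of ee if the alcohol is not fully O-borylated. Fallback: set the same centre by substrate control from L-tartaric acid. Ni/photoredox decarboxylative arylation of mono-methyl 2,3-O-isopropylidene-L-tartrate with 1-bromo-3,5-bis(methoxymethoxy)benzene (trans-selective), SmI2 α-C–O cleavage and LiBH4 reduction to the (R)-1-aryl-1,3-propanediol, primary tosylate, then Cu-catalysed coupling with hex-5-enylMgBr to reach 5.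
3. **Step 7 (cross-metathesis).** Risks are the E/Z ratio of only about 5:1, homodimers and chain-walking. Fallback: replace the alkenes by an alkyne union. Alkylate the lithium acetylide of a ring-B terminal alkyne with a ring-A primary alkyl iodide, then convert the internal alkyne to the pure E-alkene by Ru-catalysed trans-hydrosilylation/protodesilylation.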